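**Retrosynthetic overview**

- The target is an 8-methoxycoumarin whose O7 carries the chain C8H2–C7H(oxirane)–C6(CH3)(oxirane)–C5H2–C4H(O)–C3H2–C2(=C1H2)–C(=O), the carbonyl closing the γ-lactone onto the C4 oxygen.
- The lactone ring is disconnected last, to the C4 hydroxyl, the terminal alkyne C1≡C2 and CO (cyclocarbonylation). Before that, the oxirane C6–C7 is traced back to the (E)-C6=C7 alkene by reagent-controlled epoxidation.
- The strategy rests on the (E)-trisubstituted C6=C7 unit with the C6 methyl cis to C8. It is made in one operation: syn addition of CH3–Al across the terminal alkyne C6≡C7 of a C4-silyloxy hepta-1,6-diyne, then capture of the C7–Al bond by ArOCH2Cl (forms C6–CH3 and C7–C8).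
- The diyne, with C1≡C2 capped by SiMe3, comes from (S)-epichlorohydrin (source of C4) by two acetylide openings. ArOCH2Cl comes from 7-hydroxy-8-methoxycoumarin through its methylthiomethyl ether.
- Ring order: coumarin rings purchased; oxirane in step 8; α-methylene-γ-butyrolactone in step 10.

Key step: step 7

Remark: 7-hydroxy-8-methoxycoumarin is taken as a purchasable phenol; the carbinol carbon C4 keeps its geometry throughout, and its CIP label changes from R to S at the epoxidation only because the oxirane raises the priority of the C5 arm.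

**Route**

Step 1
Reactants: 1 trimethylsilylacetylene; 2 (S)-epichlorohydrin
Product: 4 (2S)-1-chloro-5-(trimethylsilyl)pent-4-yn-2-ol, via lithium (trimethylsilyl)acetylide 3 (not isolated)
Conditions: n-BuLi, THF, −78 °C; BF3·OEt2, then 2, −78 °C; aq. NH4Cl
Reagents that add atoms: n-butyllithium, [Li]CCCC (supplies the lithium of 3 only; no atom reaches 4)
Why: BF3-promoted alkynylation of an epoxide, in which the alkynyllithium opens the Lewis-acid-complexed oxirane of 2 at the unsubstituted ring carbon faster than it displaces the primary chloride, so no bond to the stereocentre is touched and the S configuration is carried into 4.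

Step 2
Reactants: 4 (2S)-1-chloro-5-(trimethylsilyl)pent-4-yn-2-ol
Product: 5 (2S)-2-[3-(trimethylsilyl)prop-2-yn-1-yl]oxirane
Conditions: NaH, THF, 0 °C → rt
Reagents that add atoms: none
Why: Intramolecular Williamson etherification (3-exo-tet) in which the alkoxide displaces the neighbouring primary chloride, the C–O bond at the stereocentre stays intact so its configuration is retained, and the non-nucleophilic hydride base in an aprotic solvent spares the C(sp)–Si bond.

Step 3
Reactants: 5 (2S)-2-[3-(trimethylsilyl)prop-2-yn-1-yl]oxirane; 6 acetylene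
Product: 8 (4R)-1-(trimethylsilyl)hepta-1,6-diyn-4-ol, via lithium acetylide 7 (not isolated)
Conditions: 6 (excess), n-BuLi, THF, −78 °C; BF3·OEt2, then 5, −78 °C; aq. NH4Cl
Reagents that add atoms: n-butyllithium, [Li]CCCC (supplies the lithium of 7 only; no atom reaches 8)
Why: A second BF3-promoted epoxide alkynylation, now with monolithium acetylide at the terminal oxirane carbon, should give the homopropargylic alcohol without touching the carbinol centre, which is stereogenic (R) only because one propargyl arm carries the silyl cap; the cold, non-basic conditions avoid silyl transfer between the two alkynes, which would erode the enantiomeric purity.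

Step 4
Reactants: 8 (4R)-1-(trimethylsilyl)hepta-1,6-diyn-4-ol
Product: 9 (4R)-4-[(tert-butyldimethylsilyl)oxy]-1-(trimethylsilyl)hepta-1,6-diyne
Conditions: TBSCl, imidazole, DMF, rt
Reagents that add atoms: tert-butyldimethylsilyl chloride, CC(C)(C)[Si](C)(C)Cl
Why: Imidazole-promoted silylation of a secondary alcohol, which masks the hydroxyl from AlMe3 and gives an ether that is stable to the Lewis acids of step 7.

Step 5
Reactants: 10 7-hydroxy-8-methoxy-2H-chromen-2-one; 11 chloromethyl methyl sulfide
Product: 12 8-methoxy-7-[(methylsulfanyl)methoxy]-2H-chromen-2-one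
Conditions: Cs2CO3, NaI (cat.), DMF, rt
Reagents that add atoms: none
Why: Williamson alkylation of the acidic 7-hydroxyl with the α-chloro sulfide, accelerated by in situ Finkelstein exchange to the iodide, should give the methylthiomethyl ether without opening the coumarin lactone.

Step 6
Reactants: 12 8-methoxy-7-[(methylsulfanyl)methoxy]-2H-chromen-2-one
Product: 13 7-(chloromethoxy)-8-methoxy-2H-chromen-2-one
Conditions: SO2Cl2 (1.0 equiv), CH2Cl2, −78 → 0 °C; volatiles removed, used crude under argon
Reagents that add atoms: sulfuryl chloride, O=S(=O)(Cl)Cl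
Why: Sulfuryl chloride chlorinates the sulfur of the O,S-acetal and the chlorosulfonium ion fragments to methanesulfenyl chloride and an aryloxymethyl cation that chloride captures (the standard conversion of methylthiomethyl ethers into chloromethyl ethers), the thioether reacting far faster at low temperature than the arene or the coumarin C3=C4 bond.

Step 7
Reactants: 9 (4R)-4-[(tert-butyldimethylsilyl)oxy]-1-(trimethylsilyl)hepta-1,6-diyne; 14 trimethylaluminium; 13 7-(chloromethoxy)-8-methoxy-2H-chromen-2-one
Product: 16 7-{[(2E,5R)-5-[(tert-butyldimethylsilyl)oxy]-3-methyl-8-(trimethylsilyl)oct-2-en-7-yn-1-yl]oxy}-8-methoxy-2H-chromen-2-one, via (E)-alkenyldimethylalane 15 (not isolated)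
Conditions: 14 (2 equiv), Cp2ZrCl2 (0.25 equiv), CH2Cl2, 0 °C → rt; excess 14 and solvent removed in vacuo; then 13, CH2Cl2, −30 → 0 °C; aq. NaHCO3
Reagents that add atoms: none
Why: Cp2ZrCl2 and AlMe3 form a methylzirconium–aluminium species that adds CH3–metal syn across the terminal alkyne of 9, methyl to the internal carbon C6 and metal to the terminal carbon C7, and transmetalation leaves the (E)-alkenyldimethylalane 15 (Negishi zirconium-catalysed carboalumination). After removal of surplus AlMe3, the Lewis-acidic aluminium activates the C–Cl bond of the α-chloro ether 13 and the alkenyl–Al bond attacks the aryloxymethyl electrophile with retention at the alkenyl carbon, forming C7–C8. The closest known case is the direct coupling of such alkenylalanes with chloromethyl methyl ether to give allylic methyl ethers, of which 13 is the aryl analogue. No ring is closed and no stereocentre is formed; the carbinol centre C4 is a spectator. The step needs three selectivities: methyl at the internal carbon, which the terminal alkyne secures; syn addition with retention in the trapping, which places the C6 methyl cis to C8 (E alkene); and reaction of only one alkyne, which the trimethylsilyl cap secures by making the other alkyne internal and hindered. The alkenyl group of 15 should transfer in preference to methyl, and the weakly nucleophilic alane should leave the coumarin lactone alone at or below 0 °C.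

Step 8
Reactants: 16 7-{[(2E,5R)-5-[(tert-butyldimethylsilyl)oxy]-3-methyl-8-(trimethylsilyl)oct-2-en-7-yn-1-yl]oxy}-8-methoxy-2H-chromen-2-one
Product: 17 7-({(2R,3R)-3-[(2S)-2-[(tert-butyldimethylsilyl)oxy]-5-(trimethylsilyl)pent-4-yn-1-yl]-3-methyloxiran-2-yl}methoxy)-8-methoxy-2H-chromen-2-one
Conditions: 1,2:4,5-di-O-isopropylidene-β-D-erythro-2,3-hexodiulo-2,6-pyranose (D-fructose-derived Shi ketone, 0.3 equiv), KHSO5 (as 2KHSO5·KHSO4·K2SO4), K2CO3, Bu4NHSO4 (cat.), MeCN/CH2(OMe)2, aq. Na2B4O7 buffer, 0 °C
Reagents that add atoms: potassium peroxymonosulfate, [K+].[O-]S(=O)(=O)OO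
Why: Shi asymmetric epoxidation, in which the dioxirane from the D-fructose-derived ketone transfers oxygen through a spiro transition state to one face of the (E)-trisubstituted alkene and should set both oxirane carbons as R (the sense known for (E)-trisubstituted alkenes such as 1-phenylcyclohexene) under reagent control, while the electrophilic oxidant should ignore the silyl alkyne and the electron-poor coumarin double bond.

Step 9
Reactants: 17 7-({(2R,3R)-3-[(2S)-2-[(tert-butyldimethylsilyl)oxy]-5-(trimethylsilyl)pent-4-yn-1-yl]-3-methyloxiran-2-yl}methoxy)-8-methoxy-2H-chromen-2-one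
Product: 18 7-({(2R,3R)-3-[(2S)-2-hydroxypent-4-yn-1-yl]-3-methyloxiran-2-yl}methoxy)-8-methoxy-2H-chromen-2-one
Conditions: Bu4NF, AcOH, THF, 0 °C → rt
Reagents that add atoms: none
Why: Fluoride cleaves the Si–O bond of the silyl ether and the Si–C(sp) bond of the alkynylsilane in one operation, and the acetic acid buffer keeps the medium from becoming basic enough to open the oxirane or the coumarin lactone.

Step 10
Reactants: 18 7-({(2R,3R)-3-[(2S)-2-hydroxypent-4-yn-1-yl]-3-methyloxiran-2-yl}methoxy)-8-methoxy-2H-chromen-2-one; 19 carbon monoxide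
Product: 20 7-({(2R,3R)-3-methyl-3-{[(2S)-4-methylidene-5-oxooxolan-2-yl]methyl}oxiran-2-yl}methoxy)-8-methoxy-2H-chromen-2-one
Conditions: PdI2 (5 mol %), PBu3 (10 mol %), 19 (about 7 atm), MeCN, 65 °C
Reagents that add atoms: none
Why: Palladium-catalysed cyclocarbonylation of a homopropargylic alcohol, in which the hydroxyl and CO form an alkoxycarbonyl complex of divalent palladium, the tethered alkyne inserts syn in a 5-exo fashion so that the carbonyl carbon bonds to the internal alkyne carbon, and protonolysis releases the α-methylene-γ-butyrolactone with the carbinol centre untouched; the tin-free catalyst is chosen so that no added Lewis acid opens the oxirane.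

**Compound list**

1 | trimethylsilylacetylene | C#C[Si](C)(C)C | starting material
2 | (S)-epichlorohydrin, (2S)-2-(chloromethyl)oxirane | ClC[C@@H]1CO1 | starting material
3 | lithium (trimethylsilyl)acetylide | [Li]C#C[Si](C)(C)C | intermediate
4 | (2S)-1-chloro-5-(trimethylsilyl)pent-4-yn-2-ol | C[Si](C)(C)C#CC[C@H](O)CCl | intermediate
5 | (2S)-2-[3-(trimethylsilyl)prop-2-yn-1-yl]oxirane | C[Si](C)(C)C#CC[C@H]1CO1 | intermediate
6 | acetylene | C#C | starting material
7 | lithium acetylide | [Li]C#C | intermediate
8 | (4R)-1-(trimethylsilyl)hepta-1,6-diyn-4-ol | C[Si](C)(C)C#CC[C@@H](CC#C)O | intermediate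
9 | (4R)-4-[(tert-butyldimethylsilyl)oxy]-1-(trimethylsilyl)hepta-1,6-diyne | C[Si](C)(C)C#CC[C@@H](CC#C)O[Si](C)(C)C(C)(C)C | intermediate
10 | 7-hydroxy-8-methoxy-2H-chromen-2-one | Oc1ccc2ccc(=O)oc2c1OC | starting material
11 | chloromethyl methyl sulfide | ClCSC | starting material
12 | 8-methoxy-7-[(methylsulfanyl)methoxy]-2H-chromen-2-one | CSCOc1ccc2ccc(=O)oc2c1OC | intermediate
13 | 7-(chloromethoxy)-8-methoxy-2H-chromen-2-one | ClCOc1ccc2ccc(=O)oc2c1OC | intermediate
14 | trimethylaluminium | C[Al](C)C | starting material
15 | [(1E,4R)-4-[(tert-butyldimethylsilyl)oxy]-2-methyl-7-(trimethylsilyl)hept-1-en-6-yn-1-yl]dimethylalane | C[Si](C)(C)C#CC[C@@H](C/C(C)=C/[Al](C)C)O[Si](C)(C)C(C)(C)C | intermediate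
16 | 7-{[(2E,5R)-5-[(tert-butyldimethylsilyl)oxy]-3-methyl-8-(trimethylsilyl)oct-2-en-7-yn-1-yl]oxy}-8-methoxy-2H-chromen-2-one | C[Si](C)(C)C#CC[C@@H](C/C(C)=C/COc1ccc2ccc(=O)oc2c1OC)O[Si](C)(C)C(C)(C)C | intermediate
17 | 7-({(2R,3R)-3-[(2S)-2-[(tert-butyldimethylsilyl)oxy]-5-(trimethylsilyl)pent-4-yn-1-yl]-3-methyloxiran-2-yl}methoxy)-8-methoxy-2H-chromen-2-one | C[Si](C)(C)C#CC[C@@H](C[C@@]3(C)O[C@@H]3COc1ccc2ccc(=O)oc2c1OC)O[Si](C)(C)C(C)(C)C | intermediate
18 | 7-({(2R,3R)-3-[(2S)-2-hydroxypent-4-yn-1-yl]-3-methyloxiran-2-yl}methoxy)-8-methoxy-2H-chromen-2-one | C#CC[C@@H](C[C@@]3(C)O[C@@H]3COc1ccc2ccc(=O)oc2c1OC)O | intermediate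
19 | carbon monoxide | [C-]#[O+] | starting material
20 | 7-({(2R,3R)-3-methyl-3-{[(2S)-4-methylidene-5-oxooxolan-2-yl]methyl}oxiran-2-yl}methoxy)-8-methoxy-2H-chromen-2-one | C=C1C[C@@H](C[C@@]2(C)O[C@@H]2COc2ccc3ccc(=O)oc3c2OC)OC1=O | target

**Step count**

Total step count: 10. Longest linear sequence: 8 steps (steps 1–4, then 7–10); steps 5 and 6 form the second branch.

**Steps most likely to fail**

1. Step 7. Three processes could defeat the trapping:
   - methyl rather than alkenyl transfer from aluminium to the chloromethyl ether;
   - ionisation of the chloromethyl ether followed by capture of the cation by the neighbouring 8-methoxy oxygen and demethylation;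
   - Lewis-acid cleavage of the allylic aryl ether once it has formed.

   Fallback, from 9 back to 16: the same zirconium-catalysed methylalumination of 9 is followed by conversion of the alkenylalane into its lithium alanate with n-BuLi and addition to paraformaldehyde. This should give (2E,5R)-5-[(tert-butyldimethylsilyl)oxy]-3-methyl-8-(trimethylsilyl)oct-2-en-7-yn-1-ol F1. Mitsunobu etherification of this primary allylic alcohol with phenol 10 (PPh3, DIAD, THF) then gives 16. Neither stage needs the chloromethyl ether or a strong Lewis acid in the presence of the coumarin.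

2. Step 10. The hydrogen iodide equivalents that shuttle through the catalytic cycle may open or rearrange the trisubstituted oxirane, which would also stall the cycle, and free phosphine may add to the α-methylene lactone as it forms.

   Fallback, from 18 back to 20: acylation of the hydroxyl of 18 with COCl2 and pyridine, then PhSeH, should give O-{(2S)-1-[(2R,3R)-3-{[(8-methoxy-2-oxo-2H-chromen-7-yl)oxy]methyl}-2-methyloxiran-2-yl]pent-4-yn-2-yl} Se-phenyl carbonoselenoate F3. Treatment with Bu3SnH and AIBN in dilute benzene at 80 °C generates the alkoxycarbonyl radical, which cyclises 5-exo-dig onto the terminal alkyne. Hydrogen transfer to the alkenyl radical gives 20 under neutral conditions.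

3. Step 8. The allylic aryloxy group lowers the nucleophilicity of the alkene, so oxygen transfer may be slow against decay of the ketone catalyst, and the facial selectivity may be insufficient.

   Fallback, from 9 back to 17, through the allylic alcohol F1 of the first fallback: Sharpless asymmetric epoxidation of F1 (Ti(OiPr)4, D-(−)-diethyl tartrate, t-BuOOH, 4 Å sieves, CH2Cl2, −20 °C) should give {(2R,3R)-3-[(2S)-2-[(tert-butyldimethylsilyl)oxy]-5-(trimethylsilyl)pent-4-yn-1-yl]-3-methyloxiran-2-yl}methanol F2. The oxirane configuration is then set by the tartrate on a geraniol-type allylic alcohol. Mitsunobu etherification of the primary hydroxyl with phenol 10 (PPh3, DIAD) gives 17 and bypasses 16.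

**Further compounds**

F1 | step 7 | (2E,5R)-5-[(tert-butyldimethylsilyl)oxy]-3-methyl-8-(trimethylsilyl)oct-2-en-7-yn-1-ol | C[Si](C)(C)C#CC[C@@H](C/C(C)=C/CO)O[Si](C)(C)C(C)(C)C
F2 | step 8 | {(2R,3R)-3-[(2S)-2-[(tert-butyldimethylsilyl)oxy]-5-(trimethylsilyl)pent-4-yn-1-yl]-3-methyloxiran-2-yl}methanol | C[Si](C)(C)C#CC[C@@H](C[C@@]1(C)O[C@@H]1CO)O[Si](C)(C)C(C)(C)C
F3 | step 10 | O-{(2S)-1-[(2R,3R)-3-{[(8-methoxy-2-oxo-2H-chromen-7-yl)oxy]methyl}-2-methyloxiran-2-yl]pent-4-yn-2-yl} Se-phenyl carbonoselenoate | C#CC[C@@H](C[C@@]3(C)O[C@@H]3COc1ccc2ccc(=O)oc2c1OC)OC(=O)[Se]c1ccccc1
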